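**Retrosynthetic overview**

1. Labels: ring A = Ca(CH2OAc)–CbH2–CcH(OH)–CdH(OAc)–CeMe2–Cf; cage = Cf, CgH2, Ch and Ci (cyclopropane CH next to Cg and next to Ca), Cj (C–CH3), CkH(OAc), with Ca as one-carbon bridge. The strategy rests on the six-membered ring Cf–Cg–Ch–Ci–Cj–Ck hidden in the nortricyclane, bridged 1,4 by Ca (Cf to Ci) and 1,3 by the Ch–Cj bond, with ring A spiro-attached at Cf.
2. Cut Ca–Ci and Ch–Cj: the cage comes from a spiro[5.5] 2-methylcyclohexenone (ring B: Ck=O, Cj=Ci) that carries a mesylate on Ch (cis to Ca) and a CHO on Ca, by one base-mediated Michael addition/enolate alkylation cascade.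
3. Ring B comes from a Nozaki–Hiyama–Kishi closure of Ci–Ch; Ch is then set by oxidation to the ene-dione and catalyst-controlled transfer hydrogenation.
4. Cf comes from two successive α′-functionalisations of (S)-4-silyloxy-5,5-dimethylcyclohexenone (prenyl for Cg–Ch, then an aldol for Ck–Cj–Ci), each expected anti to the Cd oxygen; Cc–O is added by a boronate-tethered oxa-Michael addition and the Ca carbon by methylenation/hydroboration.
5. Ring order: ring A (purchased carbocycle), ring B (step 15), then the bicyclo[2.2.1]heptanone and the cyclopropane together (step 21); the end game is reduction, inversion at Ck and acetylation.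

Key step: step 21

Remark on materials: 5 is taken as a catalogue compound (otherwise one dehydrogenation step from 2,2-dimethylcyclohexanone).
Remark on mixtures: the Ck carbinol (13–21), Ca (20–31) and the Ch carbinol (26) are carried as epimer mixtures, because each centre is later oxidised or enolised; they are left undefined in the SMILES.

**Route**

Step 1
Reactants: 1 prop-2-yn-1-ol
Product: 3 (Z)-3-iodo-2-methylprop-2-en-1-ol, via alkenylmagnesium alkoxide 2 (not isolated)
Conditions: MeMgBr (2.5 equiv), CuI (10 mol%), THF, −10 °C to rt; then I2, −10 °C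
Reagents that add atoms: methylmagnesium bromide C[Mg]Br; iodine II
Why: Copper-catalysed anti-carbomagnesiation of the propargylic alkoxide puts magnesium on the terminal carbon cis to the CH2O group (chelate) and iodinolysis goes with retention, so the (Z)-iodoalkene should result.

Step 2
Reactants: 3 (Z)-3-iodo-2-methylprop-2-en-1-ol
Product: 4 (Z)-3-iodo-2-methylprop-2-enal
Conditions: MnO2, CH2Cl2, rt, dark; used at once
Reagents that add atoms: none
Why: Neutral allylic oxidation with MnO2 should leave the (Z)-iodoalkene geometry intact.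

Step 3
Reactants: 5 6,6-dimethylcyclohex-2-en-1-one
Product: 6 (S)-6,6-dimethylcyclohex-2-en-1-ol
Conditions: (R)-2-methyl-CBS-oxazaborolidine (10 mol%), catecholborane, toluene, −78 °C
Reagents that add atoms: none
Why: Corey–Bakshi–Shibata reduction in which the quaternary C6 is the large group, so the (R)-catalyst should give the (S)-carbinol that becomes Cd.

Step 4
Reactants: 6 (S)-6,6-dimethylcyclohex-2-en-1-ol
Product: 7 (S)-tert-butyl[(6,6-dimethylcyclohex-2-en-1-yl)oxy]dimethylsilane
Conditions: TBSCl, imidazole, DMF, rt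
Reagents that add atoms: tert-butyldimethylsilyl chloride CC(C)(C)[Si](C)(C)Cl
Why: Standard silylation of a secondary alcohol.

Step 5
Reactants: 7 (S)-tert-butyl[(6,6-dimethylcyclohex-2-en-1-yl)oxy]dimethylsilane
Product: 8 (S)-4-(tert-butyldimethylsilyloxy)-5,5-dimethylcyclohex-2-en-1-one
Conditions: CrO3, 3,5-dimethylpyrazole, CH2Cl2, −20 °C
Reagents that add atoms: chromium trioxide O=[Cr](=O)=O
Why: Allylic oxidation with the CrO3–dimethylpyrazole complex should attack the open ring CH2 (future Ca) and not the neopentyl silyloxy-bearing CH, giving the 4-silyloxy enone without touching Cd.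

Step 6
Reactants: 8 (S)-4-(tert-butyldimethylsilyloxy)-5,5-dimethylcyclohex-2-en-1-one; 9 1-bromo-3-methylbut-2-ene
Product: 11 (4S,6R)-4-(tert-butyldimethylsilyloxy)-5,5-dimethyl-6-(3-methylbut-2-enyl)cyclohex-2-en-1-one, via lithium dienolate 10 (not isolated)
Conditions: LiN(iPr)2, THF, −78 °C; then 9, DMPU, −78 to −20 °C
Reagents that add atoms: 1-bromo-3-methylbut-2-ene CC(C)=CCBr
Why: Kinetic α′-enolisation (the only α′ site, as in isophorone) and SN2 alkylation with a reactive allylic bromide; the prenyl group should enter trans to OTBS, but this centre is planarised again in step 7.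

Step 7
Reactants: 11 prenyl enone; 4 (Z)-3-iodo-2-methylprop-2-enal
Product: 13 (4S,6S)-4-(tert-butyldimethylsilyloxy)-6-[(Z)-1-hydroxy-3-iodo-2-methylprop-2-enyl]-5,5-dimethyl-6-(3-methylbut-2-enyl)cyclohex-2-en-1-one, via lithium enolate 12 (not isolated)
Conditions: LiN(iPr)2, THF, −78 °C; then 4, −78 °C; AcOH quench at −78 °C
Reagents that add atoms: (Z)-3-iodo-2-methylprop-2-enal O=C/C(C)=C\I
Why: Aldol addition of the tetrasubstituted kinetic enolate; the aldehyde should add anti to the silyloxy group on Cd (1,3 across Ce), which puts Ck trans and the prenyl CH2 (Cg) cis to the Cd oxygen and so sets Cf.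

Step 8
Reactants: 13 aldol adduct
Product: 14 the 4-hydroxy enone (Cd–OH free)
Conditions: HF·pyridine, pyridine, THF, 0 °C to rt
Reagents that add atoms: none
Why: Acidic fluoride desilylation avoids the retro-aldol and elimination paths that basic fluoride could open.

Step 9
Reactants: 14 4-hydroxy enone
Product: 17 acetonide ketone (Ca=O; cis Cc/Cd O-isopropylidene on the prenyl face), via cyclic phenylboronate 15 (not isolated), via free cis-diol ketone 16 (not isolated)
Conditions: PhB(OH)2, quinuclidine (20 mol%), 4 Å molecular sieves, toluene, 40 °C; then pinacol, Me2C(OMe)2, camphorsulfonic acid, rt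
Reagents that add atoms: phenylboronic acid OB(O)c1ccccc1; 2,2-dimethoxypropane COC(C)(C)OC
Why: Boronate-tethered oxa-Michael addition: the Cd–O–B(Ph)–OH hemiester delivers its amine-activated hydroxyl to the enone β-carbon Cc on the same face, so Cc–O is cis to Cd–O; pinacol then takes the boron and the diol is ketalised in the same flask.

Step 10
Reactants: 17 acetonide ketone
Product: 18 exocyclic alkene (Ca=CH2)
Conditions: Cp2TiMe2 (3 equiv), toluene, 65 °C, dark
Reagents that add atoms: dimethyltitanocene C[Ti](C)(C1C=CC=C1)C1C=CC=C1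
Why: Petasis methylenation is non-basic, so the hindered β-alkoxy ketone should be olefinated without β-elimination.

Step 11
Reactants: 18 exocyclic alkene
Product: 20 primary alcohol Ca(H)–CH2OH, via B-alkyl-9-BBN adduct 19 (not isolated)
Conditions: 9-BBN, THF, 50 °C; then NaOH, H2O2, 0 °C
Reagents that add atoms: hydrogen peroxide OO
Why: Anti-Markovnikov hydroboration–oxidation; 9-BBN reacts with the 1,1-disubstituted alkene far faster than with the trisubstituted prenyl and iodoalkene groups, and the new centre Ca need not be controlled.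

Step 12
Reactants: 20 primary alcohol
Product: 21 primary TBS ether
Conditions: TBSCl, imidazole, CH2Cl2, 0 °C
Reagents that add atoms: tert-butyldimethylsilyl chloride CC(C)(C)[Si](C)(C)Cl
Why: Silylation should select the primary hydroxyl over the neopentyl allylic Ck carbinol.

Step 13
Reactants: 21 primary TBS ether
Product: 22 (Z)-β-iodo enone (Ck=O)
Conditions: Dess–Martin periodinane, NaHCO3, CH2Cl2, 0 °C to rt
Reagents that add atoms: none
Why: Dess–Martin oxidation of the allylic alcohol; both carbinol epimers converge on one ketone.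

Step 14
Reactants: 22 (Z)-β-iodo enone
Product: 24 aldehyde Cf–CH2–CHO (Ch), via secondary ozonide 23 (not isolated)
Conditions: O3, CH2Cl2, −78 °C (Sudan red end point); then PPh3, −78 °C to rt
Reagents that add atoms: ozone [O-][O+]=O
Why: Ozonolysis should select the electron-rich trisubstituted prenyl alkene over the electron-poor iodo enone.

Step 15
Reactants: 24 aldehyde
Product: 26 spiro γ-hydroxy enone (ring B closed), via alkenylchromium dichloride 25 (not isolated)
Conditions: CrCl2 (5 equiv), NiCl2 (2 mol%), DMF, rt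
Reagents that add atoms: none
Why: Intramolecular Nozaki–Hiyama–Kishi reaction: the (Z)-alkenylchromium (Cr on Ci, cis to Ck) adds to the aldehyde and not to the ketone, closing the six-membered ring at Ci–Ch; the Ch configuration is corrected in steps 16 and 17.

Step 16
Reactants: 26 spiro γ-hydroxy enone
Product: 27 spiro ene-dione (Ck=O and Ch=O)
Conditions: Dess–Martin periodinane, NaHCO3, CH2Cl2, rt
Reagents that add atoms: none
Why: Dess–Martin oxidation removes the uncontrolled Ch centre.

Step 17
Reactants: 27 spiro ene-dione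
Product: 28 (S)-Ch alcohol (OH cis to Ca on ring B)
Conditions: RuCl(p-cymene)[(S,S)-TsDPEN] (1 mol%), HCO2H–Et3N (5:2), CH2Cl2, rt
Reagents that add atoms: none
Why: Noyori-type asymmetric transfer hydrogenation: only the unhindered Ch=O (CH2 and CH= neighbours) should react, as in the known C4-selective reduction of 2,6,6-trimethylcyclohex-2-ene-1,4-dione, and the (S,S)-catalyst should give the (S)-carbinol.

Step 18
Reactants: 28 (S)-Ch alcohol
Product: 29 Ch mesylate
Conditions: MsCl, Et3N, CH2Cl2, −20 °C
Reagents that add atoms: methanesulfonyl chloride CS(=O)(=O)Cl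
Why: Sulfonylation with retention; the electron-poor enone should keep the allylic mesylate from ionising.

Step 19
Reactants: 29 Ch mesylate
Product: 30 primary alcohol mesylate
Conditions: HF·pyridine, pyridine, THF, 0 °C
Reagents that add atoms: none
Why: Acidic desilylation should spare the mesylate, the enone and the acetonide.

Step 20
Reactants: 30 primary alcohol mesylate
Product: 31 spiro γ-mesyloxy enone aldehyde (key precursor)
Conditions: Dess–Martin periodinane, NaHCO3, CH2Cl2, 0 °C
Reagents that add atoms: none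
Why: Buffered Dess–Martin oxidation gives the α-branched aldehyde without base; its Ca configuration is irrelevant.

Step 21
Reactants: 31 spiro γ-mesyloxy enone aldehyde
Product: 34 nortricyclanone aldehyde, via aldehyde enolate 32 (not isolated), via bicyclic ketone enolate 33 (not isolated)
Conditions: DBU, MeCN, 0 °C to rt
Reagents that add atoms: none
Why: DBU removes the aldehyde α-proton (Cf is quaternary and the enone has no α′-hydrogen), the Ca enolate adds across the boat-shaped ring B to the β-carbon Ci (5-exo-trig Michael addition, closing the bicyclo[2.2.1]heptanone), and the resulting Cj enolate displaces the exo mesylate on Ch with inversion (3-exo-tet enolate alkylation, closing the cyclopropane). The closest known reaction type is the Michael-initiated ring closure of enones with a γ-leaving group, joined to the intramolecular Michael addition of an aldehyde enolate. The strained Michael step is reversible and the irreversible cyclopropane closure should pull it through. Ci and Cj have no freedom (Ca can reach only the ring-B face it sits on, and Cj can bond to Ch only from inside the cage), Ch is inverted, which is why the (S)-mesylate cis to Ca was made in step 17, and the new quaternary Ca should form with ring A over the flat Ck/Cj bridge, not over the Cg–Ch bridge, whose exo hydrogen and exo mesylate point at it. The step needs C-alkylation to outrun base-induced loss of methanesulfonic acid and closure through the other ring-A chair; the short enolate-to-Ch distance and the exo leaving group should secure the first, the steric argument the second.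

Step 22
Reactants: 34 nortricyclanone aldehyde
Product: 35 diol (Ca–CH2OH; Ck–OH on the Ca side)
Conditions: LiAlH4, THF, −20 to 0 °C
Reagents that add atoms: none
Why: Hydride reduction of both carbonyls; the Ck ketone should be attacked from the Cg side because the ring-A Cb–H hangs over the other face (as the syn-methyl does in camphor), which leaves the hydroxyl on the Ca side.

Step 23
Reactants: 35 diol
Product: 36 primary acetate
Conditions: Ac2O (1.1 equiv), pyridine, CH2Cl2, 0 °C
Reagents that add atoms: acetic anhydride CC(=O)OC(C)=O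
Why: Acylation should select the primary hydroxyl over the shielded secondary one.

Step 24
Reactants: 36 primary acetate
Product: 38 diacetate acetonide (Ck–OAc on the Cg side), via Ck mesylate 37 (not isolated)
Conditions: MsCl, Et3N, CH2Cl2, −20 °C; then KOAc, AcOH, 50 °C
Reagents that add atoms: potassium acetate CC(=O)[O-].[K+]
Why: Solvolysis of a cyclopropylcarbinyl (3-nortricyclyl-type) mesylate: the bisected, cyclopropane-stabilised cation at Ck should be captured by acetate on the open face towards Cg, giving net inversion.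

Step 25
Reactants: 38 diacetate acetonide
Product: 39 diacetate cis-diol
Conditions: AcOH–H2O (4:1), 40 °C
Reagents that add atoms: none
Why: Mild acid hydrolysis of the acetonide should spare the acetates.

Step 26
Reactants: 39 diacetate cis-diol
Product: 41 CNP0111873.1, via dibutylstannylene acetal 40 (not isolated)
Conditions: Bu2SnO, MeOH, reflux, evaporate; then AcCl, CH2Cl2, 0 °C
Reagents that add atoms: acetyl chloride CC(=O)Cl
Why: Stannylene-acetal-directed monoacylation: in the axial/equatorial cis-diol the equatorial oxygen (Cd) is activated, and the axial Cc hydroxyl is shielded 1,3 by CH2OAc and a methyl group.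

**Compound list**

1 | prop-2-yn-1-ol | C#CCO | starting material
2 | bromomagnesium (Z)-3-(bromomagnesio)-2-methylprop-2-en-1-olate | Br[Mg]OC/C(C)=C\[Mg]Br | intermediate
3 | (Z)-3-iodo-2-methylprop-2-en-1-ol | OC/C(C)=C\I | intermediate
4 | (Z)-3-iodo-2-methylprop-2-enal | O=C/C(C)=C\I | intermediate
5 | 6,6-dimethylcyclohex-2-en-1-one | O=C1C=CCCC1(C)C | starting material
6 | (S)-6,6-dimethylcyclohex-2-en-1-ol | O[C@H]1C=CCCC1(C)C | intermediate
7 | (S)-tert-butyl[(6,6-dimethylcyclohex-2-en-1-yl)oxy]dimethylsilane | CC(C)(C)[Si](C)(C)O[C@H]1C=CCCC1(C)C | intermediate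
8 | (S)-4-(tert-butyldimethylsilyloxy)-5,5-dimethylcyclohex-2-en-1-one | O=C1C=C[C@H](O[Si](C)(C)C(C)(C)C)C(C)(C)C1 | intermediate
9 | 1-bromo-3-methylbut-2-ene (prenyl bromide) | CC(C)=CCBr | starting material
10 | lithium dienolate of 8 (Ca–OLi, Ca=Cf) | [Li]OC1=CC(C)(C)[C@@H](O[Si](C)(C)C(C)(C)C)C=C1 | intermediate
11 | (4S,6R)-4-(tert-butyldimethylsilyloxy)-5,5-dimethyl-6-(3-methylbut-2-enyl)cyclohex-2-en-1-one (prenyl trans to OTBS) | O=C1C=C[C@H](O[Si](C)(C)C(C)(C)C)C(C)(C)[C@H]1CC=C(C)C | intermediate
12 | lithium enolate of 11 | [Li]OC1=C(CC=C(C)C)C(C)(C)[C@@H](O[Si](C)(C)C(C)(C)C)C=C1 | intermediate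
13 | (4S,6S)-4-(tert-butyldimethylsilyloxy)-6-[(Z)-1-hydroxy-3-iodo-2-methylprop-2-enyl]-5,5-dimethyl-6-(3-methylbut-2-enyl)cyclohex-2-en-1-one (prenyl cis, carbinol chain trans to OTBS; carbinol epimers) | O=C1C=C[C@H](O[Si](C)(C)C(C)(C)C)C(C)(C)[C@@]1(CC=C(C)C)C(O)/C(C)=C\I | intermediate
14 | 4-hydroxy analogue of 13 (Cd–OH free) | O=C1C=C[C@H](O)C(C)(C)[C@@]1(CC=C(C)C)C(O)/C(C)=C\I | intermediate
15 | cyclic phenylboronate of the cis Cc,Cd-diol ketone | O=C1C[C@@H]2OB(c3ccccc3)O[C@@H]2C(C)(C)[C@@]1(CC=C(C)C)C(O)/C(C)=C\I | intermediate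
16 | cis Cc,Cd-diol ketone | O=C1C[C@H](O)[C@H](O)C(C)(C)[C@@]1(CC=C(C)C)C(O)/C(C)=C\I | intermediate
17 | acetonide ketone (Ca=O; Cc/Cd O-isopropylidene cis to the prenyl group on Cf) | O=C1C[C@@H]2OC(C)(C)O[C@@H]2C(C)(C)[C@@]1(CC=C(C)C)C(O)/C(C)=C\I | intermediate
18 | exocyclic alkene (Ca=CH2) | C=C1C[C@@H]2OC(C)(C)O[C@@H]2C(C)(C)[C@@]1(CC=C(C)C)C(O)/C(C)=C\I | intermediate
19 | B-alkyl-9-BBN adduct (Ca–CH2–B; carbinol as its 9-BBN borinate) | C(B1C2CCCC1CCC2)C3C[C@@H]4OC(C)(C)O[C@@H]4C(C)(C)[C@@]3(CC=C(C)C)C(OB5C6CCCC5CCC6)/C(C)=C\I | intermediate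
20 | primary alcohol Ca(H)–CH2OH (Ca epimers) | OCC1C[C@@H]2OC(C)(C)O[C@@H]2C(C)(C)[C@@]1(CC=C(C)C)C(O)/C(C)=C\I | intermediate
21 | primary TBS ether of 20 | CC(C)(C)[Si](C)(C)OCC1C[C@@H]2OC(C)(C)O[C@@H]2C(C)(C)[C@@]1(CC=C(C)C)C(O)/C(C)=C\I | intermediate
22 | (Z)-β-iodo enone (Ck=O) | CC(C)(C)[Si](C)(C)OCC1C[C@@H]2OC(C)(C)O[C@@H]2C(C)(C)[C@@]1(CC=C(C)C)C(=O)/C(C)=C\I | intermediate
23 | secondary ozonide of the prenyl group of 22 | CC(C)(C)[Si](C)(C)OCC1C[C@@H]2OC(C)(C)O[C@@H]2C(C)(C)[C@@]1(CC3OOC(C)(C)O3)C(=O)/C(C)=C\I | intermediate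
24 | aldehyde Cf–CH2–CHO with the (Z)-β-iodo enone | CC(C)(C)[Si](C)(C)OCC1C[C@@H]2OC(C)(C)O[C@@H]2C(C)(C)[C@@]1(CC=O)C(=O)/C(C)=C\I | intermediate
25 | (Z)-alkenylchromium dichloride from 24 | CC(C)(C)[Si](C)(C)OCC1C[C@@H]2OC(C)(C)O[C@@H]2C(C)(C)[C@@]1(CC=O)C(=O)/C(C)=C\[Cr](Cl)Cl | intermediate
26 | spiro γ-hydroxy enone (ring B: Ck=O, Cj(Me)=Ci, Ch–OH epimers) | CC(C)(C)[Si](C)(C)OCC1C[C@@H]2OC(C)(C)O[C@@H]2C(C)(C)[C@]13CC(O)C=C(C)C3=O | intermediate
27 | spiro ene-dione | CC(C)(C)[Si](C)(C)OCC1C[C@@H]2OC(C)(C)O[C@@H]2C(C)(C)[C@]13CC(=O)C=C(C)C3=O | intermediate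
28 | (S)-Ch alcohol (OH cis to Ca on ring B) | CC(C)(C)[Si](C)(C)OCC1C[C@@H]2OC(C)(C)O[C@@H]2C(C)(C)[C@]13C[C@H](O)C=C(C)C3=O | intermediate
29 | Ch mesylate | CC(C)(C)[Si](C)(C)OCC1C[C@@H]2OC(C)(C)O[C@@H]2C(C)(C)[C@]13C[C@H](OS(C)(=O)=O)C=C(C)C3=O | intermediate
30 | primary alcohol mesylate | OCC1C[C@@H]2OC(C)(C)O[C@@H]2C(C)(C)[C@]13C[C@H](OS(C)(=O)=O)C=C(C)C3=O | intermediate
31 | spiro γ-mesyloxy enone aldehyde (key precursor; Ca epimers) | O=CC1C[C@@H]2OC(C)(C)O[C@@H]2C(C)(C)[C@]13C[C@H](OS(C)(=O)=O)C=C(C)C3=O | intermediate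
32 | aldehyde enolate of 31 (DBU-H+ salt) | [O-]C=C1C[C@@H]2OC(C)(C)O[C@@H]2C(C)(C)[C@]13C[C@H](OS(C)(=O)=O)C=C(C)C3=O | intermediate
33 | bicyclo[2.2.1]heptanone enolate (Michael adduct; exo mesylate on Ch) | O=C[C@]12C[C@@H]4OC(C)(C)O[C@@H]4C(C)(C)[C@]13C[C@H](OS(C)(=O)=O)[C@H]2C(C)=C3[O-] | intermediate
34 | nortricyclanone aldehyde (key product) | O=C[C@]12C[C@@H]4OC(C)(C)O[C@@H]4C(C)(C)[C@]13C[C@@H]1[C@H]2[C@]1(C)C3=O | intermediate
35 | diol (Ca–CH2OH; Ck–OH on the Ca side) | OC[C@]12C[C@@H]4OC(C)(C)O[C@@H]4C(C)(C)[C@]13C[C@@H]1[C@H]2[C@]1(C)[C@@H]3O | intermediate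
36 | primary acetate of 35 | CC(=O)OC[C@]12C[C@@H]4OC(C)(C)O[C@@H]4C(C)(C)[C@]13C[C@@H]1[C@H]2[C@]1(C)[C@@H]3O | intermediate
37 | Ck mesylate of 36 | CC(=O)OC[C@]12C[C@@H]4OC(C)(C)O[C@@H]4C(C)(C)[C@]13C[C@@H]1[C@H]2[C@]1(C)[C@@H]3OS(C)(=O)=O | intermediate
38 | diacetate acetonide (Ck–OAc on the Cg side) | CC(=O)OC[C@]12C[C@@H]4OC(C)(C)O[C@@H]4C(C)(C)[C@]13C[C@@H]1[C@H]2[C@]1(C)[C@H]3OC(C)=O | intermediate
39 | diacetate cis-diol | CC(=O)OC[C@]12C[C@H](O)[C@H](O)C(C)(C)[C@]13C[C@@H]1[C@H]2[C@]1(C)[C@H]3OC(C)=O | intermediate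
40 | dibutylstannylene acetal of 39 | CC(=O)OC[C@]12C[C@@H]4O[Sn](CCCC)(CCCC)O[C@@H]4C(C)(C)[C@]13C[C@@H]1[C@H]2[C@]1(C)[C@H]3OC(C)=O | intermediate
41 | CNP0111873.1 | CC(=O)OC[C@]12C[C@H](O)[C@H](OC(C)=O)C(C)(C)[C@]13C[C@@H]1[C@H]2[C@]1(C)[C@H]3OC(C)=O | target

**Step count**

Total: 26 steps (24 in the main line, 2 for aldehyde 4). Longest linear sequence: 24 steps (5 to 41, steps 3–26).

**Steps most likely to fail**

Step 21 (key step). The base may cause elimination of methanesulfonic acid from ring B before the strained Michael closure, the closure may go through the other ring-A chair and give the Ca-epimeric cage, or the aldehyde may only epimerise. The fallback separates the two bond formations and sets out from 31. Silylation (TMSOTf, Et3N, CH2Cl2, −78 °C) gives the aldehyde trimethylsilyl enol ether F1. A catalytic silyl triflate then promotes the intramolecular Mukaiyama–Michael addition to the enone, giving after work-up the bicyclic keto aldehyde mesylate F2. F2 is closed to the cyclopropane with KOtBu in THF at −78 °C (enolate 1,3-alkylation), which returns to the route at 34.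

Step 7. Deprotonation of the hindered methine may be slow and compete with γ-deprotonation, and the crowded aldolate may revert before the quench. The fallback makes the same enolate regiospecifically by conjugate addition and sets out from 8. α′-Aminomethylation (LiN(iPr)2, then Eschenmoser salt) gives the Mannich base F3. Quaternisation with MeI and elimination with NaHCO3 give the α′-methylene enone F4. Copper-catalysed conjugate addition of 2-methylprop-1-enylmagnesium bromide (CuBr·SMe2, THF, −78 °C) to the exocyclic methylene builds the prenyl group and releases the Cf enolate, which is trapped in the same flask with 4; this returns to the route at 13.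

Step 24. The cyclopropylcarbinyl cation may open to the homoallylic (norbornenyl) cation, rearrange, or be captured on both faces. The fallback avoids the cation and sets out from 35. Meerwein–Ponndorf–Verley/Oppenauer equilibration (Al(OiPr)3, isopropanol, a little acetone, toluene, reflux) should move the hindered Ck hydroxyl to the less crowded Cg side, giving the epimeric diol F5. Acetylation of both hydroxyls (Ac2O, DMAP, pyridine) returns to the route at 38.

**Further compounds**

F1 | step 21 | trimethylsilyl enol ether of aldehyde 31 | C[Si](C)(C)OC=C1C[C@@H]2OC(C)(C)O[C@@H]2C(C)(C)[C@]13C[C@H](OS(C)(=O)=O)C=C(C)C3=O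
F2 | step 21 | bicyclo[2.2.1]heptanone keto aldehyde with exo mesylate on Ch | O=C[C@]12C[C@@H]4OC(C)(C)O[C@@H]4C(C)(C)[C@]13C[C@H](OS(C)(=O)=O)[C@H]2C(C)C3=O
F3 | step 7 | (4S)-4-(tert-butyldimethylsilyloxy)-6-(dimethylaminomethyl)-5,5-dimethylcyclohex-2-en-1-one | CN(C)CC1C(=O)C=C[C@H](O[Si](C)(C)C(C)(C)C)C1(C)C
F4 | step 7 | (S)-4-(tert-butyldimethylsilyloxy)-5,5-dimethyl-6-methylenecyclohex-2-en-1-one | C=C1C(=O)C=C[C@H](O[Si](C)(C)C(C)(C)C)C1(C)C
F5 | step 24 | epimeric diol (Ca–CH2OH; Ck–OH on the Cg side) | OC[C@]12C[C@@H]4OC(C)(C)O[C@@H]4C(C)(C)[C@]13C[C@@H]1[C@H]2[C@]1(C)[C@H]3O
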